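## The problem

Lignan numbering is used throughout: Ar1 is the aryl group on C7 and Ar2 the aryl group on C7'.

Compound 17 is a furofuran lignan: two tetrahydrofuran rings, ring A (C7–O–C9'–C8'–C8) and ring B (C7'–O–C9–C8–C8'), share the C8–C8' bond in a cis fusion, and each benzylic carbon carries its aryl group on the exo face (H7/H8 and H7'/H8' trans). The aryl groups differ (Ar1 = 4-hydroxy-3-methoxyphenyl, Ar2 = 3-hydroxy-4,5-dimethoxyphenyl), so the molecule has no symmetry and cannot come from dimerising one phenylpropanoid unit; the two halves have to be joined cross-selectively. Four contiguous stereocentres (7S, 8R, 8'R, 7'S) are present but are not equal: C8 and C8' are plain C–H centres that must be made in the absolute sense and then kept, whereas C7 and C7' are ether carbons para to an oxygen substituent, ionise easily, and can be set last under the control of C8 and C8'. The same lability is the main hazard: acid moves the benzylic ethers toward exo/endo mixtures and hydrogenolysis cleaves them, which rules out benzyl protection of the phenols and any late hydrogenation. The two phenols and the electron-rich rings also exclude unprotected organometallic steps and strong oxidants late in the route. The enabling feature is the chain C9–C8–C8'–C9': once the rings are opened at C7–O and C7'–O it is a 2,3-disubstituted butane-1,4-diol, the reduced form of a butenolide with C9' as carbonyl, C8' as α-carbon, C8 as β-carbon and C9 as γ-carbon. On that butenolide C8 is an electrophile and C8' becomes a nucleophile after conjugate addition, so C7 can arrive as an acyl-anion equivalent and C7' as an aldehyde in one operation, and a single stereocentre on C9 can direct both new ring centres.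

## Retrosynthesis

**Phenols unmasked last (17 from 16).** Only the two O–Si bonds are cut. Silyl ethers are chosen over benzyl ethers because hydrogenolysis would also cleave the C7–O and C7'–O bonds of the furofuran, whereas fluoride touches nothing else in 16. The precursor is no simpler in skeleton, but its phenols are masked through the organolithium, hydride and acid steps.

**Both rings from an open-chain tetraol (16 from 15).** The cuts are C7–O (ring A) and C7'–O (ring B), each at the benzylic carbon. The neighbouring cut at O–C9' and O–C9 (displacement at the primary carbons) would retain the benzylic configuration and so require C7 and C7' to be set correctly beforehand. Cutting at the benzylic carbons asks nothing of them, because a p-oxygenated benzylic cation is planar and forms from either epimer. Tetraol 15 is acyclic and only C8 and C8' matter in it. The forward reaction must close each ring with the aryl group trans to the adjacent ring carbon and must not be left to equilibrate.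

**Oxidation-state adjustment (15 from 14, 14 from 13).** No skeletal bond is cut. Tetraol 15 is the fully reduced form of keto lactone 14, which has C7 as aryl ketone, C9' as lactone carbonyl and C9 as the acetal carbon of a 5-alkoxybutyrolactone. One hydride reagent therefore delivers all four hydroxyl groups and expels the auxiliary alcohol. The ketone is the unmasked form of the 1,3-dithiane in 13. This brings the problem back to a five-membered lactone in which C8 and C8' are ring stereocentres whose trans relationship is both the kinetic and the thermodynamic one.

**Three-component disconnection (13 from 3, 10 and 5).** The cuts are C7–C8 and C8'–C7'. Cutting C8–C8' instead would mean an oxidative coupling of two different enolates with no handle on cross-selectivity, and making the two benzylic bonds in separate operations would cost steps. The chosen cut removes both aryl-bearing carbons at once and leaves three simple pieces: the acyl-anion equivalent 3, the butenolide 10 with one bought stereocentre, and the aldehyde 5. The forward reaction must add 1,4, must take the face of 10 opposite the menthyloxy group, and must trap the enolate on carbon before it is protonated.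

**The three components.** Dithiane 3 comes from silylated vanillin 2 (two C–S bonds) and 2 from vanillin 1 (O–Si). Aldehyde 5 comes from the commercial phenol 4 (O–Si). Furanone 10 comes from 5-hydroxy-2(5H)-furanone 8 and (−)-menthol 9 (acetal C–O), with the C5 configuration selected by crystallisation, and 8 from furfural 6 by addition of singlet oxygen. Each of these steps has only to be clean.

## Roads not taken

**Alternative 1: epoxide radical cascade.**
- **Cut:** C8–C8' together with C7'–O, leading back to the epoxy cinnamyl ether A1, in which C7 already carries its ether oxygen and C8–C9 is a terminal epoxide.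
- **Forward key step:** Cp2TiCl (trivalent titanium, generated from Cp2TiCl2 and Zn) opens the epoxide to the C8 radical, which cyclises 5-exo onto the cinnamyl double bond and closes ring A. The benzylic C7' radical is captured by titanium, and iodine turns that species into an electrophile that the C9 alkoxide attacks, closing ring B to give the bis-pivalate A2.
- **Merits:** both rings and three stereocentres form in one flask, every carbon is already at its final oxidation level, and A1 is only a few steps from the two aldehydes. On step count and on closing the rings in the key step this road is better than the chosen one.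
- **Weak points:** the absolute configuration rests on C7 of A1, a benzylic allylic ether centre with no cheap chiral-pool source; it would need a kinetic resolution or an asymmetric addition. The relay from C7 to C8 and C8' passes through a planar radical, and that from C8' to C7' through a configurationally labile benzylic titanium or iodide species, so three centres are only loosely controlled. Stoichiometric titanium and iodine force the phenols to be worn as esters.
- **Comparison:** the chosen plan is longer, but its chirality is bought in crystalline form in 10 and relayed through two closed-shell steps with a clear facial bias, and C7 and C7' are set afterwards by a closure whose selectivity follows from the C8 and C8' centres.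

**Alternative 2: oxygen insertion into a cyclobutanone.**
- **Cut:** the C9–O and O–C7' bonds, that is, removal of the ring-B oxygen. The precursor is cyclobutanone A3, in which ring A is intact and C8, C9 (as ketone), C7' and C8' form a four-membered ring.
- **Forward key step:** mCPBA adds to the C9 carbonyl and the Criegee intermediate rearranges with migration of the electron-rich benzylic C7' with retention (Baeyer–Villiger), giving lactone A4.
- **Merits:** the C7'–O bond is made stereospecifically. In this respect the road is better than the chosen plan, which sets C7' by kinetic capture of a cation.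
- **Weak points:** A3 already contains ring A and all four stereocentres, so the problem is moved into its preparation. That would be a cycloaddition of an aryl ketene to an enantioenriched 2-aryl-2,5-dihydrofuran, in which only a remote aryl group distinguishes the two olefin carbons. A peracid has to be used on two electron-rich arenes. A4 carries C9 as a lactone carbonyl on an ionisable benzylic ester, so two further reductive steps are needed.
- **Comparison:** the chosen plan gives up stereospecificity at C7' but builds its key-step precursors 3, 5 and 10 in one or two routine steps each and keeps C9 and C9' at oxidation levels that one hydride step removes.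

**Alternative 3: double transfer hydrogenation and bis-lactonisation.**
- **Cut:** C7–O and C7'–O at the lactone oxidation level together with both carbinol C–H bonds, leading back to the diaroylsuccinate A5.
- **Forward key step:** RuCl(p-cymene)[(S,S)-TsDPEN] (divalent ruthenium) with formic acid and triethylamine reduces both aryl ketones to S carbinols while C8 and C8' epimerise through the β-keto ester enols. Each carbinol lactonises onto the ester of the other half, giving the cis-fused bis-lactone A6.
- **Merits:** the chirality comes from a catalyst instead of a stoichiometric auxiliary, and all four stereocentres and both rings are set in one step. In atom economy and in reagent control over C7 and C7' this road is superior.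
- **Weak points:** A5 is unsymmetrical, so it must be made by a cross-coupling of two different aroylacetates, where homo-coupling competes. The dynamic resolution must correct two labile centres in a molecule whose two ketones differ electronically, and after the first lactonisation the remaining centre sits on a ring where enolisation and catalyst preference need not cooperate. A6 is a double benzylic ester. Taking both carbonyls to CH2 needs either two reductive steps on an ionisable substrate or LiAlH4 followed by acid re-closure, which gives a single diastereomer of 15 and the same end game as here.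
- **Comparison:** the chosen plan uses an auxiliary, which is recovered in step 8, but each of its bonds forms by a reaction type established on this substrate class, and its cross-selectivity is built in because the two aryl carbons enter as different reagents.

Key step: step 6

Assumption: both carbinol epimers at C7' (and later C7) converge in step 9, so compounds 13 to 15 are carried as epimer mixtures and their SMILES leave these centres open.

## Route

Step 1
Reactants: 1 vanillin
Product: 2 4-(tert-butyldimethylsilyloxy)-3-methoxybenzaldehyde
Conditions: TBSCl, imidazole, DMF, rt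
Reagents that add atoms: tert-butyldimethylsilyl chloride, CC(C)(C)[Si](C)(C)Cl
Why: Imidazole-promoted O-silylation of a phenol; the aldehyde is inert, and the silyl ether is chosen because it can later be removed by fluoride without touching benzylic ethers.

Step 2
Reactants: 2 4-(tert-butyldimethylsilyloxy)-3-methoxybenzaldehyde
Product: 3 2-[4-(tert-butyldimethylsilyloxy)-3-methoxyphenyl]-1,3-dithiane
Conditions: HS(CH2)3SH, BF3·OEt2 (cat.), CH2Cl2, 0 °C to rt
Reagents that add atoms: propane-1,3-dithiol, SCCCS
Why: Lewis-acid-catalysed dithioacetalisation of an aromatic aldehyde; catalytic BF3·OEt2 at 0 °C leaves the aryl silyl ether intact, and the product holds the acidic C–H that makes C7 an acyl-anion equivalent.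

Step 3
Reactants: 4 3-hydroxy-4,5-dimethoxybenzaldehyde
Product: 5 3-(tert-butyldimethylsilyloxy)-4,5-dimethoxybenzaldehyde
Conditions: TBSCl, imidazole, DMF, rt
Reagents that add atoms: tert-butyldimethylsilyl chloride, CC(C)(C)[Si](C)(C)Cl
Why: Same phenol silylation as in step 1; it removes the acidic proton that would otherwise quench the lithium enolate in step 6.

Step 4
Reactants: 6 furfural
Product: 8 5-hydroxy-2(5H)-furanone (racemic), via furfural endoperoxide 7 (not isolated)
Conditions: O2, hν (visible), methylene blue (cat.), MeOH, rt
Reagents that add atoms: dioxygen, O=O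
Why: Dye-sensitised singlet-oxygen [4+2] cycloaddition to the furan gives endoperoxide 7; methanolysis expels the formyl carbon as methyl formate and leaves the γ-hydroxybutenolide, a standard preparation of this pseudo-acid.

Step 5
Reactants: 8 5-hydroxy-2(5H)-furanone; 9 (−)-menthol
Product: 10 (5R)-5-[(1R,2S,5R)-menthyloxy]-2(5H)-furanone
Conditions: CSA (cat.), toluene, reflux (Dean–Stark); crystallisation from petroleum ether, −20 °C; mother liquor re-equilibrated with CSA and cropped again
Reagents that add atoms: none
Why: Acid-catalysed acetalisation of the γ-hydroxybutenolide gives both C5 epimers, of which the (5R) epimer is the crystalline one; the acetal centre epimerises under acid, so the mother liquor can be recycled, and C5 is set by diastereomer crystallisation against the three fixed centres of menthol.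

Step 6
Reactants: 3 2-[4-(tert-butyldimethylsilyloxy)-3-methoxyphenyl]-1,3-dithiane; 10 (5R)-5-[(1R,2S,5R)-menthyloxy]-2(5H)-furanone; 5 3-(tert-butyldimethylsilyloxy)-4,5-dimethoxybenzaldehyde
Product: 13 dithianyl aldol lactone (3S,4R,5R; both C7' epimers), via lithiated dithiane 11 (not isolated), via lithium lactone enolate 12 (not isolated)
Conditions: 3, n-BuLi, THF, −78 to −30 °C; then 10, −78 °C; then 5, −78 °C; AcOH, −78 °C
Reagents that add atoms: none
Why: n-BuLi removes the C2 proton of 3 to give the sulfur- and aryl-stabilised anion 11, which adds in Michael fashion to the β-carbon of 10 (bond C7–C8) to give the lithium enolate 12; 12 is then intercepted by the non-enolisable aldehyde 5 in an aldol addition (bond C8'–C7'), and cold AcOH protonates the aldolate before retro-aldol can set in. The closest known reaction type is the tandem conjugate addition and enolate trapping of 2-lithio-2-aryl-1,3-dithianes with 5-alkoxy-2(5H)-furanones. No ring is closed. C8 is controlled by the acetal centre C9: the menthyloxy group shields its own face of the planar butenolide, so 11 enters anti and C8 becomes R. C8' is controlled by C8: the aldehyde approaches the enolate face opposite the bulky dithianyl group, which makes the lactone 3,4-trans, the relationship that later becomes the cis ring fusion. C7' is not controlled beyond the preference of the ring-locked E enolate for the anti aldol through a closed chair (Zimmerman–Traxler) transition state, and it need not be, since it is re-set in step 9. The step needs 1,4- over 1,2-addition, secured by the soft, delocalised character of 11 in THF at −78 °C, and it needs the second C–C bond to form before proton transfer, secured by an aldehyde without α-hydrogens that is added only after 10 is consumed.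

Step 7
Reactants: 13 dithianyl aldol lactone
Product: 14 keto lactone (3S,4R,5R; both C7' epimers)
Conditions: Hg(ClO4)2·3H2O, CaCO3, THF/H2O (5:1), 0 °C
Reagents that add atoms: water, O
Why: Thiophilic Hg(ClO4)2 (divalent mercury) binds sulfur and hydrolyses the thioketal to the aryl ketone, while CaCO3 takes up the perchloric acid so that the aryl silyl ethers, the benzylic alcohol and the acetal lactone see neither acid nor fluoride. C8 and C8' are not touched, and the all-trans lactone is the thermodynamic arrangement in any case should H8 exchange.

Step 8
Reactants: 14 keto lactone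
Product: 15 (2R,3R)-2-{[4-(tert-butyldimethylsilyloxy)-3-methoxyphenyl](hydroxy)methyl}-3-{[3-(tert-butyldimethylsilyloxy)-4,5-dimethoxyphenyl](hydroxy)methyl}butane-1,4-diol (C7 and C7' epimers)
Conditions: LiAlH4, THF, 0 °C to rt; Na2SO4·10H2O quench
Reagents that add atoms: none
Why: Global hydride reduction: LiAlH4 reduces the aryl ketone to the carbinol and the acylal-type lactone to the 1,4-diol (the first hydride opens the lactone, the C9 hemiacetal collapses with loss of menthoxide, and both aldehydes are reduced), which releases (−)-menthol for recovery. The new C7 carbinol forms as a mixture, which is harmless, and C8 and C8' carry through because hydride delivery outpaces enolisation; partial loss of an aryl silyl group would not matter since both are removed in step 10.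

Step 9
Reactants: 15 tetraol
Product: 16 (1S,3aR,4S,6aR)-1-[4-(tert-butyldimethylsilyloxy)-3-methoxyphenyl]-4-[3-(tert-butyldimethylsilyloxy)-4,5-dimethoxyphenyl]tetrahydro-1H,3H-furo[3,4-c]furan
Conditions: CSA (0.1 equiv), CH2Cl2, 4 Å MS, 0 °C to rt, quench with Et3N at full conversion
Reagents that add atoms: none
Why: Acid-catalysed dehydrative etherification of SN1 type: each p-oxygenated benzylic alcohol ionises to a quinoid benzylic cation that is captured by the primary hydroxyl on the neighbouring carbon (C9'–OH at C7, C9–OH at C7') in a five-membered closure, so both carbinol epimers converge. Under kinetic control the cation adopts the rotamer with H8 (or H8') eclipsing the aryl plane (allylic 1,3-strain) and the tethered oxygen attacks from its own side, placing each aryl trans to the adjacent ring carbon, that is exo, while the relationship of C8 and C8' from step 6 makes the bicycle cis-fused. Catalytic acid, low temperature and an early quench are specified because prolonged acid would equilibrate exo and endo ethers.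

Step 10
Reactants: 16 bis-silyl furofuran
Product: 17 (1S,3aR,4S,6aR)-1-(4-hydroxy-3-methoxyphenyl)-4-(3-hydroxy-4,5-dimethoxyphenyl)tetrahydro-1H,3H-furo[3,4-c]furan (target, 7S,7'S,8R,8'R)
Conditions: Bu4NF, AcOH, THF, 0 °C
Reagents that add atoms: none
Why: Fluoride-induced cleavage of both aryl silyl ethers, driven by the Si–F bond; AcOH buffers the phenoxides against aerial oxidation, and the benzylic ethers, which tolerate neither acid nor hydrogenolysis, are inert to fluoride, so no stereocentre is at risk.

## Compound list

1 | vanillin | COc1cc(C=O)ccc1O | starting material
2 | 4-(tert-butyldimethylsilyloxy)-3-methoxybenzaldehyde | COc1cc(C=O)ccc1O[Si](C)(C)C(C)(C)C | intermediate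
3 | 2-[4-(tert-butyldimethylsilyloxy)-3-methoxyphenyl]-1,3-dithiane | COc1cc(C2SCCCS2)ccc1O[Si](C)(C)C(C)(C)C | intermediate
4 | 3-hydroxy-4,5-dimethoxybenzaldehyde | COc1cc(C=O)cc(O)c1OC | starting material
5 | 3-(tert-butyldimethylsilyloxy)-4,5-dimethoxybenzaldehyde | COc1cc(C=O)cc(O[Si](C)(C)C(C)(C)C)c1OC | intermediate
6 | furfural | O=Cc1ccco1 | starting material
7 | furfural endoperoxide (2,3,7-trioxabicyclo[2.2.1]hept-5-ene-1-carbaldehyde, racemic, not isolated) | O=CC12C=CC(OO1)O2 | intermediate
8 | 5-hydroxy-2(5H)-furanone (racemic) | O=C1C=CC(O)O1 | intermediate
9 | (−)-menthol, (1R,2S,5R) | CC(C)[C@@H]1CC[C@@H](C)C[C@H]1O | starting material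
10 | (5R)-5-[(1R,2S,5R)-menthyloxy]-2(5H)-furanone | O=C1C=C[C@H](O[C@@H]2C[C@H](C)CC[C@H]2C(C)C)O1 | intermediate
11 | 2-lithio-2-[4-(tert-butyldimethylsilyloxy)-3-methoxyphenyl]-1,3-dithiane (not isolated) | COc1cc(C2([Li])SCCCS2)ccc1O[Si](C)(C)C(C)(C)C | intermediate
12 | lithium enolate of the (4R,5R) Michael adduct of 11 and 10 (not isolated) | COc1cc(C2(SCCCS2)[C@H]3[C@H](O[C@@H]4C[C@H](C)CC[C@H]4C(C)C)OC(O[Li])=C3)ccc1O[Si](C)(C)C(C)(C)C | intermediate
13 | (3S,4R,5R)-3-{[3-(tert-butyldimethylsilyloxy)-4,5-dimethoxyphenyl](hydroxy)methyl}-4-{2-[4-(tert-butyldimethylsilyloxy)-3-methoxyphenyl]-1,3-dithian-2-yl}-5-[(1R,2S,5R)-menthyloxy]dihydrofuran-2(3H)-one, both C7' epimers | COc1cc(C2(SCCCS2)[C@H]3[C@H](O[C@@H]4C[C@H](C)CC[C@H]4C(C)C)OC(=O)[C@@H]3C(O)c3cc(O[Si](C)(C)C(C)(C)C)c(OC)c(OC)c3)ccc1O[Si](C)(C)C(C)(C)C | intermediate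
14 | (3S,4R,5R)-4-[4-(tert-butyldimethylsilyloxy)-3-methoxybenzoyl]-3-{[3-(tert-butyldimethylsilyloxy)-4,5-dimethoxyphenyl](hydroxy)methyl}-5-[(1R,2S,5R)-menthyloxy]dihydrofuran-2(3H)-one, both C7' epimers | COc1cc(C(=O)[C@H]2[C@H](O[C@@H]3C[C@H](C)CC[C@H]3C(C)C)OC(=O)[C@@H]2C(O)c2cc(O[Si](C)(C)C(C)(C)C)c(OC)c(OC)c2)ccc1O[Si](C)(C)C(C)(C)C | intermediate
15 | (2R,3R)-2-{[4-(tert-butyldimethylsilyloxy)-3-methoxyphenyl](hydroxy)methyl}-3-{[3-(tert-butyldimethylsilyloxy)-4,5-dimethoxyphenyl](hydroxy)methyl}butane-1,4-diol, C7 and C7' epimers | COc1cc(C(O)[C@@H](CO)[C@H](CO)C(O)c2cc(O[Si](C)(C)C(C)(C)C)c(OC)c(OC)c2)ccc1O[Si](C)(C)C(C)(C)C | intermediate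
16 | (1S,3aR,4S,6aR)-1-[4-(tert-butyldimethylsilyloxy)-3-methoxyphenyl]-4-[3-(tert-butyldimethylsilyloxy)-4,5-dimethoxyphenyl]tetrahydro-1H,3H-furo[3,4-c]furan | COc1cc([C@H]2OC[C@H]3[C@@H]2CO[C@@H]3c2cc(O[Si](C)(C)C(C)(C)C)c(OC)c(OC)c2)ccc1O[Si](C)(C)C(C)(C)C | intermediate
17 | (1S,3aR,4S,6aR)-1-(4-hydroxy-3-methoxyphenyl)-4-(3-hydroxy-4,5-dimethoxyphenyl)tetrahydro-1H,3H-furo[3,4-c]furan | COc1cc([C@H]2OC[C@H]3[C@@H]2CO[C@@H]3c2cc(O)c(OC)c(OC)c2)ccc1O | target

## Step count and risks

Total step count: 10. Longest linear sequence: 7 steps (steps 1, 2, 6, 7, 8, 9, 10 from vanillin; the furfural branch, steps 4, 5, 6 to 10, is equally long).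

**Step 6 (key step).** The most likely failure is incomplete capture of the enolate: the nucleophilic carbon C8' sits next to the carbon bearing the quaternary dithiane, so the aldol may be slow or may revert on work-up, and the enolate is then simply protonated; 1,2-addition of the anion to the lactone carbonyl is a lesser risk. Fallback: separate the two bond formations. From 3 and 10, the conjugate addition alone is run and quenched to give the Michael adduct (4R,5R)-4-{2-[4-(tert-butyldimethylsilyloxy)-3-methoxyphenyl]-1,3-dithian-2-yl}-5-[(1R,2S,5R)-menthyloxy]dihydrofuran-2(3H)-one F1. F1 is then enolised with LDA at −78 °C, transmetallated with ZnCl2 to a less basic, more tightly chelating zinc enolate, and treated with 5. The aldol takes the same face, anti to the dithianyl group, and the sequence returns to the route at 13.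

**Step 9.** The most likely failure is loss of kinetic control: re-ionisation of the closed benzylic ethers drifts the mixture toward the exo/endo equilibrium, and capture of one cation by the other benzylic hydroxyl or loss of a silyl group may accompany it. Fallback: give up kinetic control and work under thermodynamic control with recycling. From 15, the closure is driven to equilibrium with a stronger acid (TsOH, CH2Cl2, rt) and 16 is separated by chromatography from its 7-epimer F2 and its 7'-epimer F3. F2 and F3 are returned to the same acid, where they re-enter the equilibrium through the same benzylic cations, and further crops of 16 are taken. The sequence returns to the route at 16.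

**Step 7.** The most likely failure is base- or Lewis-acid-induced β-elimination across C8–C9 once the ketone is unmasked, since H8 becomes acidic and the acetal carbon carries two leaving groups; slow hydrolysis at the hindered thioketal is a second concern. Fallback: reduce before unmasking, so that the ketone never sits next to the acetal lactone. From 13, LiAlH4 in THF gives the dithianyl triol F4 with loss of menthol. Hydrolysis of the thioketal with Hg(ClO4)2 and CaCO3 in aqueous THF then gives the keto triol F5, in equilibrium with its five-membered hemiketal on the C9' hydroxyl. NaBH4 in MeOH at 0 °C reduces F5 and returns the sequence to the route at 15.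

**Step 8.** The most likely failure is retro-aldol cleavage at the C7' alkoxide before the lactone carbonyl is reduced, which would shed the Ar2 unit. Fallback: cap the aldol hydroxyl first. From 14, TESOTf and 2,6-lutidine in CH2Cl2 at −78 °C give the C7' triethylsilyl ether F6, in which no β-alkoxide can form. LiAlH4 then gives the triol mono-silyl ether F7. Under the conditions of step 9 the benzylic silyl ether ionises as the alcohol does, and the sequence returns to the route at 16.

## Further compounds

F1 | step 6 | (4R,5R)-4-{2-[4-(tert-butyldimethylsilyloxy)-3-methoxyphenyl]-1,3-dithian-2-yl}-5-[(1R,2S,5R)-menthyloxy]dihydrofuran-2(3H)-one | COc1cc(C2(SCCCS2)[C@H]2[C@H](O[C@@H]3C[C@H](C)CC[C@H]3C(C)C)OC(=O)C2)ccc1O[Si](C)(C)C(C)(C)C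
F2 | step 9 | 7-epimer of 16 (Ar1 endo) | COc1cc([C@@H]2OC[C@H]3[C@@H]2CO[C@@H]3c2cc(O[Si](C)(C)C(C)(C)C)c(OC)c(OC)c2)ccc1O[Si](C)(C)C(C)(C)C
F3 | step 9 | 7'-epimer of 16 (Ar2 endo) | COc1cc([C@H]2OC[C@H]3[C@@H]2CO[C@H]3c2cc(O[Si](C)(C)C(C)(C)C)c(OC)c(OC)c2)ccc1O[Si](C)(C)C(C)(C)C
F4 | step 7 | (2R,3R)-2-{2-[4-(tert-butyldimethylsilyloxy)-3-methoxyphenyl]-1,3-dithian-2-yl}-3-{[3-(tert-butyldimethylsilyloxy)-4,5-dimethoxyphenyl](hydroxy)methyl}butane-1,4-diol, C7' epimers | COc1cc(C2(SCCCS2)[C@@H](CO)[C@H](CO)C(O)c2cc(O[Si](C)(C)C(C)(C)C)c(OC)c(OC)c2)ccc1O[Si](C)(C)C(C)(C)C
F5 | step 7 | (2R,3R)-2-[4-(tert-butyldimethylsilyloxy)-3-methoxybenzoyl]-3-{[3-(tert-butyldimethylsilyloxy)-4,5-dimethoxyphenyl](hydroxy)methyl}butane-1,4-diol, C7' epimers (open keto form) | COc1cc(C(=O)[C@@H](CO)[C@H](CO)C(O)c2cc(O[Si](C)(C)C(C)(C)C)c(OC)c(OC)c2)ccc1O[Si](C)(C)C(C)(C)C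
F6 | step 8 | C7' triethylsilyl ether of 14, C7' epimers | COc1cc(C(=O)[C@H]2[C@H](O[C@@H]3C[C@H](C)CC[C@H]3C(C)C)OC(=O)[C@@H]2C(O[Si](CC)(CC)CC)c2cc(O[Si](C)(C)C(C)(C)C)c(OC)c(OC)c2)ccc1O[Si](C)(C)C(C)(C)C
F7 | step 8 | C7' triethylsilyl ether of 15, C7 and C7' epimers | COc1cc(C(O)[C@@H](CO)[C@H](CO)C(O[Si](CC)(CC)CC)c2cc(O[Si](C)(C)C(C)(C)C)c(OC)c(OC)c2)ccc1O[Si](C)(C)C(C)(C)C
A1 | alternative 1 | epoxy cinnamyl ether, bis-pivalate (C7 as in the target, either epoxide epimer at C8) | COc1cc([C@H](C2CO2)OC/C=C/c2cc(OC(=O)C(C)(C)C)c(OC)c(OC)c2)ccc1OC(=O)C(C)(C)C
A2 | alternative 1 | bis-pivalate of the target | COc1cc([C@H]2OC[C@H]3[C@@H]2CO[C@@H]3c2cc(OC(=O)C(C)(C)C)c(OC)c(OC)c2)ccc1OC(=O)C(C)(C)C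
A3 | alternative 2 | ring-A-fused cyclobutanone with C9 as ketone and Ar2 on C7', bis-triisopropylsilyl ether | COc1cc([C@H]2OC[C@H]3[C@@H]2C(=O)[C@@H]3c2cc(O[Si](C(C)C)(C(C)C)C(C)C)c(OC)c(OC)c2)ccc1O[Si](C(C)C)(C(C)C)C(C)C
A4 | alternative 2 | bicyclic lactone with C9 as carbonyl, bis-triisopropylsilyl ether | COc1cc([C@H]2OC[C@H]3[C@@H]2C(=O)O[C@@H]3c2cc(O[Si](C(C)C)(C(C)C)C(C)C)c(OC)c(OC)c2)ccc1O[Si](C(C)C)(C(C)C)C(C)C
A5 | alternative 3 | dimethyl 2-[4-(tert-butyldimethylsilyloxy)-3-methoxybenzoyl]-3-[3-(tert-butyldimethylsilyloxy)-4,5-dimethoxybenzoyl]succinate (C8 and C8' configurationally labile) | COC(=O)C(C(=O)c1ccc(O[Si](C)(C)C(C)(C)C)c(OC)c1)C(C(=O)OC)C(=O)c1cc(O[Si](C)(C)C(C)(C)C)c(OC)c(OC)c1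
A6 | alternative 3 | di-exo cis-fused bis-lactone with C9 and C9' as carbonyls, bis-tert-butyldimethylsilyl ether | COc1cc([C@H]2OC(=O)[C@H]3[C@@H]2C(=O)O[C@@H]3c2cc(O[Si](C)(C)C(C)(C)C)c(OC)c(OC)c2)ccc1O[Si](C)(C)C(C)(C)C
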